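C1(OH)–C2(Ar)–O3–C4H2–C5(H)–C6(Ar)–O7–C8H2, fusion bond C1–C5; ring 1 = C1,C2,O3,C4,C5; ring 2 = C1,C5,C6,O7,C8; Ar = 3,4-dimethoxyphenyl.
Enabling feature: in ring 1 the tertiary C1–OH is vicinal to the benzylic C2–O3 bond and C8H2–O is allylic to a C1=C2 arylidene, so one C1–C2 epoxide of an allylic alcohol, opened at C2 by the C4 hydroxyl, supplies both oxygens.
Retrosynthesis: cut O7–C8 (ring 2, SN2 at C8), then C2–O3 (ring 1, epoxide opening), then the epoxide oxygen, the C1=C2 alkene (lactone aldol–dehydration) and C5–C6 (aldol of a succinate imide).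
Forward: C5–C6 bond, γ-lactone C4–O–C8(=O), C1=C2, reduction to the 1,4-diol, epoxide, ring 1 (key step), ring 2 last.
Stereochemistry: C5 and C6 from the (R)-benzyloxazolidinone syn-aldol; C1 and C2 from the L-(+)-tartrate epoxidation of the (E)-alkene, C2 being inverted in the opening; the trans fusion follows because C8 and C6 end up trans on ring 1.

Key step: step 9

Remark on the chemistry: the SMILES is read literally, so C1–OH and C5–H lie on opposite faces and the target is the trans-fused (1S,2R,5S,6R)-bicycle; ring 2 is therefore closed last, kinetically and under non-acidic conditions.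

Step 1
Reactants: 1 (R)-4-benzyl-1,3-oxazolidin-2-one; 2 4-tert-butoxy-4-oxobutanoic acid (mono-tert-butyl succinate)
Product: 4 tert-butyl 4-[(4R)-4-benzyl-2-oxo-1,3-oxazolidin-3-yl]-4-oxobutanoate, via mixed pivalic anhydride 3 (not isolated)
Conditions: PivCl, Et3N, THF, −20 °C; then 1, LiCl, −20 °C → rt
Reagents that add atoms: none
Why: N-acylation of the oxazolidinone through a mixed pivalic anhydride (LiCl-assisted) is the standard entry to Evans imides and leaves the tert-butyl ester untouched; no stereocentre is formed.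

Step 2
Reactants: 4 tert-butyl 4-[(4R)-4-benzyl-2-oxo-1,3-oxazolidin-3-yl]-4-oxobutanoate; 5 3,4-dimethoxybenzaldehyde
Product: 8 tert-butyl (3R,4R)-3-{[(4R)-4-benzyl-2-oxo-1,3-oxazolidin-3-yl]carbonyl}-4-(3,4-dimethoxyphenyl)-4-hydroxybutanoate, via Z-boron enolate 6 (not isolated), via boron aldolate 7 (not isolated)
Conditions: Bu2BOTf, iPr2NEt, CH2Cl2, −78 → 0 °C; 5, −78 → 0 °C; then pH 7 buffer, MeOH, H2O2, 0 °C
Reagents that add atoms: none
Why: Evans syn-aldol reaction, in which the Z-dibutylboron enolate reacts through a chair Zimmerman–Traxler transition state on the face away from the benzyl group of the (R)-auxiliary and so sets C5 and C6 (both R at this stage, syn) in one step; the hindered tert-butyl ester should keep the new hydroxyl from lactonising.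

Step 3
Reactants: 8 syn-aldol adduct
Product: 9 tert-butyl (3R,4R)-3-{[(4R)-4-benzyl-2-oxo-1,3-oxazolidin-3-yl]carbonyl}-4-[(tert-butyldimethylsilyl)oxy]-4-(3,4-dimethoxyphenyl)butanoate
Conditions: TBSOTf, 2,6-lutidine, CH2Cl2, −78 → 0 °C
Reagents that add atoms: tert-butyldimethylsilyl trifluoromethanesulfonate, CC(C)(C)[Si](C)(C)OS(=O)(=O)C(F)(F)F
Why: silyl triflate silylation of the secondary benzylic alcohol is fast at low temperature and blocks O7 against retro-aldol, against lactonisation onto C8 and, in step 9, against attack on the epoxide; no stereocentre changes.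

Step 4
Reactants: 9 silylated aldol imide
Product: 11 (4S)-4-[(R)-[(tert-butyldimethylsilyl)oxy](3,4-dimethoxyphenyl)methyl]oxolan-2-one, via hydroxy tert-butyl ester 10 (not isolated)
Conditions: NaBH4, THF/H2O, 0 °C → rt; then CSA (cat.), CH2Cl2, rt
Reagents that add atoms: none
Why: borohydride reduction cleaves the N-acyl oxazolidinone to the primary C4 alcohol (the auxiliary is released) and acid-catalysed lactonisation of the γ-hydroxy tert-butyl ester (5-exo-trig acyl transfer) closes the C4–O–C8(=O) lactone; C5 and C6 are not touched.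

Step 5
Reactants: 11 β-substituted γ-butyrolactone; 5 3,4-dimethoxybenzaldehyde
Product: 13 (4S)-3-[(3,4-dimethoxyphenyl)(hydroxy)methyl]-4-[(R)-[(tert-butyldimethylsilyl)oxy](3,4-dimethoxyphenyl)methyl]oxolan-2-one (mixture of diastereomers at the two new centres), via lithium enolate 12 (not isolated)
Conditions: LiN(SiMe3)2, THF, −78 °C; 5, −78 °C; aq. NH4Cl
Reagents that add atoms: none
Why: aldol addition of the lactone enolate (C1) to the aldehyde forms the C1–C2 bond; the two new centres are removed in step 6, so their configuration does not matter.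

Step 6
Reactants: 13 β-hydroxy lactone
Product: 15 (3E,4S)-3-(3,4-dimethoxybenzylidene)-4-[(R)-[(tert-butyldimethylsilyl)oxy](3,4-dimethoxyphenyl)methyl]oxolan-2-one, via mesylate 14 (not isolated)
Conditions: MsCl, Et3N, CH2Cl2, 0 °C; then DBU, rt
Reagents that add atoms: none
Why: E1cB elimination of the mesylate gives the conjugated arylidene lactone, and the (E) isomer (aryl trans to the lactone carbonyl, cis to C5) is the thermodynamic product of this kind of dehydration.

Step 7
Reactants: 15 (E)-arylidene lactone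
Product: 16 (2E,3S)-2-(3,4-dimethoxybenzylidene)-3-[(R)-[(tert-butyldimethylsilyl)oxy](3,4-dimethoxyphenyl)methyl]butane-1,4-diol
Conditions: iBu2AlH (excess), CH2Cl2, −78 → 0 °C; aq. potassium sodium tartrate
Reagents that add atoms: none
Why: 1,2-reduction of the unsaturated lactone by the aluminium hydride gives the allylic C8 alcohol and the C4 alcohol without touching the alkene or the silyl ether.

Step 8
Reactants: 16 (E)-2-arylidene-1,4-diol
Product: 17 (2S,3R)-3-[(tert-butyldimethylsilyl)oxy]-3-(3,4-dimethoxyphenyl)-2-[(2S,3S)-3-(3,4-dimethoxyphenyl)-2-(hydroxymethyl)oxiran-2-yl]propan-1-ol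
Conditions: Ti(OiPr)4 (1 equiv), L-(+)-diethyl tartrate (1.2 equiv), tBuOOH, 4 Å MS, CH2Cl2, −25 °C; non-acidic work-up
Reagents that add atoms: tert-butyl hydroperoxide, CC(C)(C)OO
Why: Sharpless asymmetric epoxidation of the primary allylic alcohol (C8–OH), in which L-(+)-tartrate gives the (2S,3S)-oxiranemethanol sense known for (E)-2-substituted cinnamyl alcohols, so C1 and C2 are both set as S with the aryl group cis to C5; stoichiometric titanium tartrate is used because the C4 hydroxyl also binds titanium.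

Step 9
Reactants: 17 C1–C2 epoxy diol
Product: 18 (2R,3S,4S)-2-(3,4-dimethoxyphenyl)-3-(hydroxymethyl)-4-[(R)-[(tert-butyldimethylsilyl)oxy](3,4-dimethoxyphenyl)methyl]oxolan-3-ol
Conditions: CSA (10 mol %), CH2Cl2, −20 → 0 °C
Reagents that add atoms: none
Why: Camphorsulfonic acid protonates the oxirane oxygen, the C2–O bond stretches because C2 is a 3,4-dimethoxybenzylic position, and the C4 hydroxyl attacks C2 from the side opposite the departing oxygen, forming C2–O3 and leaving the former oxirane oxygen as the tertiary C1–OH. The closest known reaction type is the acid-catalysed endo-selective opening of aryl-substituted 2,3-epoxy alcohols by a tethered hydroxyl to give 2-aryl-3-hydroxytetrahydrofurans. Ring 1 (C1, C2, O3, C4, C5) closes in the 5-endo mode with respect to the epoxide; the 4-exo alternative (attack at C1) is disfavoured because C1 is fully substituted and has no cation-stabilising group. C2 is the only centre that changes: it is inverted (S in 17, R in 18) under control of the epoxide configuration, which came from the tartrate and the (E) alkene geometry, while C1 keeps its configuration because its C–O bond is never broken. The step needs regioselectivity for C2 and the C4 oxygen as the only nucleophile: the first is secured by benzylic stabilisation, the second by the silyl group on O7 (attack by O7 would give a 2,5-diaryl tetrahydrofuran) and by the fact that the C8 hydroxyl could only form a four-membered ring. Low temperature, a catalytic sulfonic acid and a non-polar solvent should keep the opening ion-paired so that inversion holds, and the resulting C2 configuration (aryl cis to the small OH, trans to CH2OH) is also expected to be the more stable one.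

Step 10
Reactants: 18 ring 1 diol
Product: 19 [(2R,3S,4S)-2-(3,4-dimethoxyphenyl)-3-hydroxy-4-[(R)-[(tert-butyldimethylsilyl)oxy](3,4-dimethoxyphenyl)methyl]oxolan-3-yl]methyl 4-methylbenzenesulfonate
Conditions: TsCl, Et3N, Bu2SnO (cat.), CH2Cl2, 0 °C → rt
Reagents that add atoms: 4-methylbenzenesulfonyl chloride, Cc1ccc(cc1)S(Cl)(=O)=O
Why: tin-catalysed regioselective monosulfonylation of a 1,2-diol at the primary hydroxyl turns C8 into the electrophile for ring 2, and the tertiary C1–OH does not react.

Step 11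
Reactants: 19 primary tosylate
Product: 20 1-ethoxyethyl ether of 19 at the tertiary C1 oxygen (mixture of epimers at the acetal carbon)
Conditions: ethyl vinyl ether, PPTS (cat.), CH2Cl2, 0 °C → rt
Reagents that add atoms: ethyl vinyl ether, C=COCC
Why: acid-catalysed acetalisation masks the C1–OH, which under base would otherwise close an oxirane onto C8 much faster than O7 can form the strained ring 2; an acetal, unlike a silyl group, cannot migrate to the neighbouring O7 alkoxide.

Step 12
Reactants: 20 acetal-protected tosylate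
Product: 22 1-ethoxyethyl ether of the target at the C1 oxygen, via desilylated hydroxy tosylate 21 (not isolated)
Conditions: Bu4NF, 4 Å MS, THF, 0 → 60 °C
Reagents that add atoms: none
Why: fluoride desilylation frees the C6 alkoxide, which displaces the C8 tosylate in an intramolecular Williamson etherification (5-exo-tet) and closes ring 2; the bicycle is trans-fused because C8 and C6 are trans on ring 1, and no stereocentre is touched since C8 is a CH2 group.

Step 13
Reactants: 22 protected bicycle
Product: 23 (1S,2R,5S,6R)-2,6-bis(3,4-dimethoxyphenyl)-3,7-dioxabicyclo[3.3.0]octan-1-ol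
Conditions: PPTS (cat.), EtOH, 0 °C → rt
Reagents that add atoms: none
Why: mild acid-catalysed transacetalisation removes the 1-ethoxyethyl group under conditions that should not ionise the benzylic C–O bonds of the strained bicycle.

Compound list
1 | (R)-4-benzyl-1,3-oxazolidin-2-one | O=C1N[C@H](Cc2ccccc2)CO1 | starting material
2 | 4-tert-butoxy-4-oxobutanoic acid (mono-tert-butyl succinate) | OC(=O)CCC(=O)OC(C)(C)C | starting material
3 | mixed anhydride of 2 with pivalic acid (formed in the flask) | CC(C)(C)C(=O)OC(=O)CCC(=O)OC(C)(C)C | intermediate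
4 | tert-butyl 4-[(4R)-4-benzyl-2-oxo-1,3-oxazolidin-3-yl]-4-oxobutanoate | CC(C)(C)OC(=O)CCC(=O)N1[C@H](Cc2ccccc2)COC1=O | intermediate
5 | 3,4-dimethoxybenzaldehyde (veratraldehyde) | COc1ccc(C=O)cc1OC | starting material
6 | (Z)-dibutylboron enolate of 4 (formed in the flask) | CCCCB(CCCC)O/C(=C\CC(=O)OC(C)(C)C)N1[C@H](Cc2ccccc2)COC1=O | intermediate
7 | O-dibutylboryl aldolate of 8 (formed in the flask) | O=C(N1[C@H](Cc2ccccc2)COC1=O)[C@H](CC(=O)OC(C)(C)C)[C@@H](OB(CCCC)CCCC)c1ccc(OC)c(OC)c1 | intermediate
8 | tert-butyl (3R,4R)-3-{[(4R)-4-benzyl-2-oxo-1,3-oxazolidin-3-yl]carbonyl}-4-(3,4-dimethoxyphenyl)-4-hydroxybutanoate | O=C(N1[C@H](Cc2ccccc2)COC1=O)[C@H](CC(=O)OC(C)(C)C)[C@@H](O)c1ccc(OC)c(OC)c1 | intermediate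
9 | tert-butyldimethylsilyl ether of 8 at the benzylic oxygen | O=C(N1[C@H](Cc2ccccc2)COC1=O)[C@H](CC(=O)OC(C)(C)C)[C@@H](O[Si](C)(C)C(C)(C)C)c1ccc(OC)c(OC)c1 | intermediate
10 | tert-butyl (3S,4R)-4-[(tert-butyldimethylsilyl)oxy]-4-(3,4-dimethoxyphenyl)-3-(hydroxymethyl)butanoate (formed in the flask) | OC[C@H](CC(=O)OC(C)(C)C)[C@@H](O[Si](C)(C)C(C)(C)C)c1ccc(OC)c(OC)c1 | intermediate
11 | (4S)-4-[(R)-[(tert-butyldimethylsilyl)oxy](3,4-dimethoxyphenyl)methyl]oxolan-2-one | O=C1C[C@@H](CO1)[C@@H](O[Si](C)(C)C(C)(C)C)c1ccc(OC)c(OC)c1 | intermediate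
12 | lithium enolate of 11 (formed in the flask) | [Li]OC1=C[C@@H](CO1)[C@@H](O[Si](C)(C)C(C)(C)C)c1ccc(OC)c(OC)c1 | intermediate
13 | (4S)-3-[(3,4-dimethoxyphenyl)(hydroxy)methyl]-4-[(R)-[(tert-butyldimethylsilyl)oxy](3,4-dimethoxyphenyl)methyl]oxolan-2-one, mixture at C3 and the new carbinol carbon | COc1ccc(cc1OC)C(O)C2C(=O)OC[C@H]2[C@@H](O[Si](C)(C)C(C)(C)C)c3ccc(OC)c(OC)c3 | intermediate
14 | methanesulfonate of 13 (formed in the flask) | COc1ccc(cc1OC)C(OS(C)(=O)=O)C2C(=O)OC[C@H]2[C@@H](O[Si](C)(C)C(C)(C)C)c3ccc(OC)c(OC)c3 | intermediate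
15 | (3E,4S)-3-(3,4-dimethoxybenzylidene)-4-[(R)-[(tert-butyldimethylsilyl)oxy](3,4-dimethoxyphenyl)methyl]oxolan-2-one | COc1ccc(cc1OC)/C=C2/C(=O)OC[C@H]2[C@@H](O[Si](C)(C)C(C)(C)C)c3ccc(OC)c(OC)c3 | intermediate
16 | (2E,3S)-2-(3,4-dimethoxybenzylidene)-3-[(R)-[(tert-butyldimethylsilyl)oxy](3,4-dimethoxyphenyl)methyl]butane-1,4-diol | COc1ccc(cc1OC)/C=C(/CO)[C@@H](CO)[C@@H](O[Si](C)(C)C(C)(C)C)c2ccc(OC)c(OC)c2 | intermediate
17 | (2S,3R)-3-[(tert-butyldimethylsilyl)oxy]-3-(3,4-dimethoxyphenyl)-2-[(2S,3S)-3-(3,4-dimethoxyphenyl)-2-(hydroxymethyl)oxiran-2-yl]propan-1-ol | COc1ccc(cc1OC)[C@@H]2O[C@]2(CO)[C@@H](CO)[C@@H](O[Si](C)(C)C(C)(C)C)c3ccc(OC)c(OC)c3 | intermediate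
18 | (2R,3S,4S)-2-(3,4-dimethoxyphenyl)-3-(hydroxymethyl)-4-[(R)-[(tert-butyldimethylsilyl)oxy](3,4-dimethoxyphenyl)methyl]oxolan-3-ol | COc1ccc(cc1OC)[C@H]2OC[C@@H]([C@@H](O[Si](C)(C)C(C)(C)C)c3ccc(OC)c(OC)c3)[C@]2(O)CO | intermediate
19 | primary 4-methylbenzenesulfonate of 18 (C8–OTs, C1–OH free) | COc1ccc(cc1OC)[C@H]2OC[C@@H]([C@@H](O[Si](C)(C)C(C)(C)C)c3ccc(OC)c(OC)c3)[C@]2(O)COS(=O)(=O)c4ccc(C)cc4 | intermediate
20 | 1-ethoxyethyl ether of 19 at the C1 oxygen (acetal carbon undefined) | COc1ccc(cc1OC)[C@H]2OC[C@@H]([C@@H](O[Si](C)(C)C(C)(C)C)c3ccc(OC)c(OC)c3)[C@]2(OC(C)OCC)COS(=O)(=O)c4ccc(C)cc4 | intermediate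
21 | 20 without the silyl group on O7 (formed in the flask) | COc1ccc(cc1OC)[C@H]2OC[C@@H]([C@@H](O)c3ccc(OC)c(OC)c3)[C@]2(OC(C)OCC)COS(=O)(=O)c4ccc(C)cc4 | intermediate
22 | (1S,2R,5S,6R)-2,6-bis(3,4-dimethoxyphenyl)-1-(1-ethoxyethoxy)-3,7-dioxabicyclo[3.3.0]octane (acetal carbon undefined) | COc1ccc([C@H]2OC[C@H]3[C@H](c4ccc(OC)c(OC)c4)OC[C@]23OC(C)OCC)cc1OC | intermediate
23 | (1S,2R,5S,6R)-2,6-bis(3,4-dimethoxyphenyl)-3,7-dioxabicyclo[3.3.0]octan-1-ol | COc1ccc([C@H]2OC[C@H]3[C@H](c4ccc(OC)c(OC)c4)OC[C@]23O)cc1OC | target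

Total step count: 13. Longest linear sequence: 13 steps (2 → 23; the route is fully linear).

Steps most likely to fail

Step 12. The displacement at the neopentyl-type C8 has to build a strained trans-fused bicycle, so the liberated alkoxide may cyclise too slowly and the tosylate may instead be consumed by fluoride substitution or by participation of the acetal oxygen. The fallback sets out from 18 and closes ring 2 at the aldehyde oxidation level instead of by SN2. Parikh–Doering oxidation (SO3·pyridine, DMSO, iPr2NEt) of the primary C8 alcohol should give the α-hydroxy aldehyde F1. Treating it with Et3SiH and catalytic BiBr3 in MeCN at −20 → 0 °C is a reductive etherification: the O7 silyl ether adds to the activated C8 carbonyl and the cyclic oxocarbenium ion is reduced by the silane. The free C1–OH cannot compete, since it could only form a three-membered hemiacetal, so no protection is needed. The sequence comes back to the route at 23.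

Step 8. The 1,4-diol may occupy both exchangeable sites on titanium, which slows turnover and can lower facial selectivity, and the titanium alkoxide may open the electron-rich aryl epoxide in the flask before it is isolated. The fallback sets out from 10, isolated after the borohydride reduction instead of being lactonised, and keeps the two primary oxygens different throughout.
- The C4 hydroxyl is silylated (Et3SiCl, imidazole) to the triethylsilyl ether F2.
- The ester enolate F3 (LiN(iPr)2, THF, −78 °C) is added to 5 to give the aldol adducts F4.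
- Mesylation to F5 and DBU elimination give the (E)-arylidene ester F6.
- iBu2AlH reduces the ester to the allylic alcohol F7.
- Sharpless epoxidation with catalytic Ti(OiPr)4 and L-(+)-diethyl tartrate should then give the epoxy alcohol F8, which has no free internal nucleophile and can be isolated.
- Buffered fluoride (Bu4NF, AcOH, THF, 0 °C) removes only the primary triethylsilyl group.

This comes back to the route at 17, which is taken directly into step 9.

Step 9. Ionisation to a free dimethoxybenzylic cation would erode the inversion at C2, and acid may also start to cleave the benzylic silyl ether. The fallback sets out from 17 and replaces kinetic stereospecificity by thermodynamic control. The opening is run under deliberately reversible conditions (TsOH·H2O, CH2Cl2, rt) so that 18 and its C2 epimer F9 interconvert through reversible ionisation of the benzylic C2–O3 bond, as is known for 2-aryltetrahydrofuran lignans. The equilibrium should favour the isomer with the aryl group cis to the small C1–OH and trans to CH2OH, so the sequence comes back to the route at 18.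

Further compounds
F1 | step 12 | (2R,3R,4S)-4-[(R)-[(tert-butyldimethylsilyl)oxy](3,4-dimethoxyphenyl)methyl]-2-(3,4-dimethoxyphenyl)-3-hydroxyoxolane-3-carbaldehyde | COc1ccc(cc1OC)[C@H]2OC[C@@H]([C@@H](O[Si](C)(C)C(C)(C)C)c3ccc(OC)c(OC)c3)[C@]2(O)C=O
F2 | step 8 | tert-butyl (3S,4R)-4-[(tert-butyldimethylsilyl)oxy]-4-(3,4-dimethoxyphenyl)-3-{[(triethylsilyl)oxy]methyl}butanoate | CC[Si](CC)(CC)OC[C@H](CC(=O)OC(C)(C)C)[C@@H](O[Si](C)(C)C(C)(C)C)c1ccc(OC)c(OC)c1
F3 | step 8 | lithium enolate of F2 | CC[Si](CC)(CC)OC[C@H](C=C(O[Li])OC(C)(C)C)[C@@H](O[Si](C)(C)C(C)(C)C)c1ccc(OC)c(OC)c1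
F4 | step 8 | aldol adducts of F2 with 5 (tert-butyl ester, mixture at the two new centres) | COc1ccc(cc1OC)C(O)C(C(=O)OC(C)(C)C)[C@@H](CO[Si](CC)(CC)CC)[C@@H](O[Si](C)(C)C(C)(C)C)c2ccc(OC)c(OC)c2
F5 | step 8 | methanesulfonate of F4 | COc1ccc(cc1OC)C(OS(C)(=O)=O)C(C(=O)OC(C)(C)C)[C@@H](CO[Si](CC)(CC)CC)[C@@H](O[Si](C)(C)C(C)(C)C)c2ccc(OC)c(OC)c2
F6 | step 8 | tert-butyl (2E,3S,4R)-4-[(tert-butyldimethylsilyl)oxy]-2-(3,4-dimethoxybenzylidene)-4-(3,4-dimethoxyphenyl)-3-{[(triethylsilyl)oxy]methyl}butanoate | COc1ccc(cc1OC)/C=C(/C(=O)OC(C)(C)C)[C@@H](CO[Si](CC)(CC)CC)[C@@H](O[Si](C)(C)C(C)(C)C)c2ccc(OC)c(OC)c2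
F7 | step 8 | (E)-allylic alcohol, as 16 but with the C4 hydroxyl as its triethylsilyl ether | COc1ccc(cc1OC)/C=C(/CO)[C@@H](CO[Si](CC)(CC)CC)[C@@H](O[Si](C)(C)C(C)(C)C)c2ccc(OC)c(OC)c2
F8 | step 8 | epoxy alcohol, as 17 but with the C4 hydroxyl as its triethylsilyl ether | COc1ccc(cc1OC)[C@@H]2O[C@]2(CO)[C@@H](CO[Si](CC)(CC)CC)[C@@H](O[Si](C)(C)C(C)(C)C)c3ccc(OC)c(OC)c3
F9 | step 9 | (2S,3S,4S)-epimer of 18 (aryl at C2 on the other face) | COc1ccc(cc1OC)[C@@H]2OC[C@@H]([C@@H](O[Si](C)(C)C(C)(C)C)c3ccc(OC)c(OC)c3)[C@]2(O)CO
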